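**Assumptions**
- Geranyl means (2E)-3,7-dimethylocta-2,6-dien-1-yl and MOM means CH2OCH3; the target is the (2S)-flavanone (at C2: O1 > aryl > C3 > H), i.e. 6-geranylhesperetin.
- 5,7-Dihydroxychromone, geranyl bromide, (3-hydroxy-4-methoxyphenyl)boronic acid and the Rh/ligand components are bought.
- The (S) hand of the ligand is a prediction from the Hayashi–Miyaura quadrant model, not a recalled result; it is checked by chiral HPLC/CD on the first run and the antipode is used if the sense is opposite.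

**Retrosynthetic overview**
1. Target ⇒ its 5,7-bis-MOM ether (acidic removal of the MOM groups last).
2. C2–aryl bond ⇒ Rh-catalysed asymmetric 1,4-addition of (3-hydroxy-4-methoxyphenyl)boronic acid to 6-geranyl-5,7-bis(MOM-oxy)chromone; this sets 2S.
3. C6–geranyl bond ⇒ C-geranylation of 5,7-dihydroxychromone with geranyl bromide.
4. Ring order: no ring is built. The A/C chromone bicycle is bought, the B ring is attached as a unit, and the pyranone becomes the chromanone in the conjugate addition.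

**Route**

Step 1
Reactants: 1 5,7-dihydroxy-4H-chromen-4-one; 2 geranyl bromide, (2E)-1-bromo-3,7-dimethylocta-2,6-diene
Product: 3 6-geranyl-5,7-dihydroxy-4H-chromen-4-one
Conditions: NaOMe (3 equiv), MeOH, 0 °C → rt, 2 (1.5 equiv) added dropwise; 1 M HCl work-up; SiO2 chromatography
Reagents that add atoms: none
Why: Nuclear C-alkylation of an ambident phenoxide (SN2 at the primary allylic bromide, so the 2E alkene is untouched): in methanol the phenoxide oxygens are hydrogen-bonded and carbon attacks, and C6, between the two phenoxide oxygens, is more nucleophilic than C8, so the 6-geranyl isomer is expected as the main C-alkylation product (about 20–30 %), separated from the 8-isomer, the 6,8-dialkylated compound and the 7-O-ether, with HMBC from the chelated 5-OH to the substituted C6 as proof of regiochemistry.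

Step 2
Reactants: 3 6-geranyl-5,7-dihydroxy-4H-chromen-4-one
Product: 5 6-geranyl-5,7-bis(methoxymethoxy)-4H-chromen-4-one, via 7-O-MOM chromone 4 (not isolated)
Conditions: NaH (3 equiv), MOMCl (3 equiv), DMF, 0 °C → rt
Reagents that add atoms: chloromethyl methyl ether (MOMCl), COCCl
Why: Williamson-type O-alkylation (MOM ether formation): NaH forms both phenoxides, the free 7-oxygen reacts first (4) and the chelated 5-oxygen follows with excess MOMCl, which removes both acidic OH groups before the rhodium step; there is no stereocentre to lose.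

Step 3
Reactants: 5 6-geranyl-5,7-bis(methoxymethoxy)-4H-chromen-4-one; 6 (3-hydroxy-4-methoxyphenyl)boronic acid
Product: 7 (2S)-6-geranyl-2-(3-hydroxy-4-methoxyphenyl)-5,7-bis(methoxymethoxy)chroman-4-one
Conditions: [Rh(OH)((S)-MeO-F12-BIPHEP)]2 (3 mol % Rh), 6 (3 equiv), toluene/H2O 10:1, 40 °C
Reagents that add atoms: none
Why: Rhodium(I)-catalysed asymmetric 1,4-addition of an arylboronic acid (Hayashi–Miyaura reaction): the aryl–Rh species adds across C2=C3 and the electron-poor chiral bisphosphine delivers the aryl group to the C2 Re face (O1 > C3 > H), which gives 2S, after which water protonates the rhodium enolate; isolated trisubstituted alkenes, MOM ethers and the free phenol of 6 should be tolerated under these base-free conditions.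

Step 4
Reactants: 7 (2S)-6-geranyl-2-(3-hydroxy-4-methoxyphenyl)-5,7-bis(methoxymethoxy)chroman-4-one
Product: 9 (2S)-6-geranyl-5,7-dihydroxy-2-(3-hydroxy-4-methoxyphenyl)chroman-4-one (the target), via 7-O-MOM flavanone 8 (not isolated)
Conditions: cat. HCl (about 0.5 M), MeOH, 40 °C, stopped at full conversion (HPLC); NaHCO3 work-up
Reagents that add atoms: none
Why: Acid-catalysed acetal cleavage (MOM ether methanolysis): each OCH2OCH3 group is passed to methanol as dimethoxymethane, the 5-O-MOM next to the carbonyl first (8), and in dilute acid at 40 °C the chromanone ring should not open, so 2S is kept, while the trisubstituted alkenes are protonated too slowly to cyclise onto the new phenols.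

**Compound list**
1 | 5,7-dihydroxy-4H-chromen-4-one | O=c1ccoc2cc(O)cc(O)c12 | starting material
2 | geranyl bromide, (2E)-1-bromo-3,7-dimethylocta-2,6-diene | BrC/C=C(\C)CCC=C(C)C | starting material
3 | 6-[(2E)-3,7-dimethylocta-2,6-dien-1-yl]-5,7-dihydroxy-4H-chromen-4-one | O=c1ccoc2cc(O)c(C/C=C(\C)CCC=C(C)C)c(O)c12 | intermediate
4 | 6-[(2E)-3,7-dimethylocta-2,6-dien-1-yl]-5-hydroxy-7-(methoxymethoxy)-4H-chromen-4-one | O=c1ccoc2cc(OCOC)c(C/C=C(\C)CCC=C(C)C)c(O)c12 | intermediate (not isolated)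
5 | 6-[(2E)-3,7-dimethylocta-2,6-dien-1-yl]-5,7-bis(methoxymethoxy)-4H-chromen-4-one | O=c1ccoc2cc(OCOC)c(C/C=C(\C)CCC=C(C)C)c(OCOC)c12 | intermediate
6 | (3-hydroxy-4-methoxyphenyl)boronic acid | COc1ccc(B(O)O)cc1O | starting material
7 | (2S)-6-[(2E)-3,7-dimethylocta-2,6-dien-1-yl]-2-(3-hydroxy-4-methoxyphenyl)-5,7-bis(methoxymethoxy)-2,3-dihydro-4H-chromen-4-one | COc1ccc([C@@H]2CC(=O)c3c(cc(OCOC)c(C/C=C(\C)CCC=C(C)C)c3OCOC)O2)cc1O | intermediate
8 | (2S)-6-[(2E)-3,7-dimethylocta-2,6-dien-1-yl]-5-hydroxy-2-(3-hydroxy-4-methoxyphenyl)-7-(methoxymethoxy)-2,3-dihydro-4H-chromen-4-one | COc1ccc([C@@H]2CC(=O)c3c(cc(OCOC)c(C/C=C(\C)CCC=C(C)C)c3O)O2)cc1O | intermediate (not isolated)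
9 | (2S)-6-[(2E)-3,7-dimethylocta-2,6-dien-1-yl]-5,7-dihydroxy-2-(3-hydroxy-4-methoxyphenyl)-2,3-dihydro-4H-chromen-4-one | COc1ccc([C@@H]2CC(=O)c3c(cc(O)c(C/C=C(\C)CCC=C(C)C)c3O)O2)cc1O | target

**Totals**
Total step count: 4. Longest linear sequence: 4 steps (1 → 3 → 5 → 7 → 9).

**Three steps most likely to fail**

Step 1 (C6 against C8 and O-alkylation; low yield). The fallback sets out from 1 and comes back at 5, and fixes the position with a halogen instead of relying on phenoxide selectivity. Compound 1 is protected at the non-chelated 7-OH only (MOMCl 1.1 equiv, K2CO3, acetone) to give 5-hydroxy-7-(methoxymethoxy)-4H-chromen-4-one F1. The free 5-OH then directs iodination to its ortho position (NIS, DMF, rt) to give 5-hydroxy-6-iodo-7-(methoxymethoxy)-4H-chromen-4-one F2. MOM protection (NaH, MOMCl, DMF) gives 6-iodo-5,7-bis(methoxymethoxy)-4H-chromen-4-one F3. Stille coupling (Pd2(dba)3, AsPh3, DMF, 80 °C) with tributyl[(2E)-3,7-dimethylocta-2,6-dien-1-yl]stannane F4, made from 2 and Bu3SnLi in THF at −78 °C, gives 5; the linear-to-branched ratio and E/Z purity are checked by NMR.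

Step 3 (electron-rich 5,7-dialkoxychromone as acceptor, protodeboronation of the electron-rich boronic acid, uncertain sense of induction). The fallback sets out from 5 and comes back at 7, and rebuilds the C ring by oxa-Michael closure followed by resolution. Aqueous NaOH in EtOH at reflux opens the pyranone of 5 and removes C2 as formate to give 1-[3-geranyl-6-hydroxy-2,4-bis(methoxymethoxy)phenyl]ethan-1-one F5. Claisen–Schmidt condensation with isovanillin (KOH, EtOH, rt; the 3-phenoxide is meta to the aldehyde and does not deactivate it) gives (2E)-1-[3-geranyl-6-hydroxy-2,4-bis(methoxymethoxy)phenyl]-3-(3-hydroxy-4-methoxyphenyl)prop-2-en-1-one F6. NaOAc in EtOH at reflux closes the only free ortho-phenol onto the enone and gives racemic 6-geranyl-2-(3-hydroxy-4-methoxyphenyl)-5,7-bis(methoxymethoxy)chroman-4-one F7, with the 6-geranyl regiochemistry fixed because the other ortho-oxygen is still a MOM ether. Preparative chiral SFC (amylose tris(3,5-dimethylphenylcarbamate) phase) gives 7 and the (2R)-enantiomer of 7 F8, which is recycled to F6 with base.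

Step 4 (acid-induced cyclisation of the geranyl chain onto the 5- or 7-phenol, or partial loss of ee). The fallback sets out from 3 and comes back at 9, and replaces the acid-labile groups by fluoride-labile ones. Compound 3 is silylated (TBSOTf, 2,6-lutidine, CH2Cl2, 0 °C) to give 6-geranyl-5,7-bis(tert-butyldimethylsilyloxy)-4H-chromen-4-one F9. The Rh-catalysed addition of 6 under the step 3 conditions gives (2S)-6-geranyl-5,7-bis(tert-butyldimethylsilyloxy)-2-(3-hydroxy-4-methoxyphenyl)chroman-4-one F10. Et3N·3HF in THF at 0 °C removes both silyl groups and gives 9 under near-neutral conditions that neither protonate the alkenes nor open the chromanone ring.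

**Further compounds**
F1 | step 1 | 5-hydroxy-7-(methoxymethoxy)-4H-chromen-4-one | O=c1ccoc2cc(OCOC)cc(O)c12
F2 | step 1 | 5-hydroxy-6-iodo-7-(methoxymethoxy)-4H-chromen-4-one | O=c1ccoc2cc(OCOC)c(I)c(O)c12
F3 | step 1 | 6-iodo-5,7-bis(methoxymethoxy)-4H-chromen-4-one | O=c1ccoc2cc(OCOC)c(I)c(OCOC)c12
F4 | step 1 | tributyl[(2E)-3,7-dimethylocta-2,6-dien-1-yl]stannane | CCCC[Sn](CCCC)(CCCC)C/C=C(\C)CCC=C(C)C
F5 | step 3 | 1-[3-[(2E)-3,7-dimethylocta-2,6-dien-1-yl]-6-hydroxy-2,4-bis(methoxymethoxy)phenyl]ethan-1-one | CC(=O)c1c(O)cc(OCOC)c(C/C=C(\C)CCC=C(C)C)c1OCOC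
F6 | step 3 | (2E)-1-[3-[(2E)-3,7-dimethylocta-2,6-dien-1-yl]-6-hydroxy-2,4-bis(methoxymethoxy)phenyl]-3-(3-hydroxy-4-methoxyphenyl)prop-2-en-1-one | COc1ccc(/C=C/C(=O)c2c(O)cc(OCOC)c(C/C=C(\C)CCC=C(C)C)c2OCOC)cc1O
F7 | step 3 | racemic 6-[(2E)-3,7-dimethylocta-2,6-dien-1-yl]-2-(3-hydroxy-4-methoxyphenyl)-5,7-bis(methoxymethoxy)-2,3-dihydro-4H-chromen-4-one | COc1ccc(C2CC(=O)c3c(cc(OCOC)c(C/C=C(\C)CCC=C(C)C)c3OCOC)O2)cc1O
F8 | step 3 | (2R)-6-[(2E)-3,7-dimethylocta-2,6-dien-1-yl]-2-(3-hydroxy-4-methoxyphenyl)-5,7-bis(methoxymethoxy)-2,3-dihydro-4H-chromen-4-one | COc1ccc([C@H]2CC(=O)c3c(cc(OCOC)c(C/C=C(\C)CCC=C(C)C)c3OCOC)O2)cc1O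
F9 | step 4 | 5,7-bis(tert-butyldimethylsilyloxy)-6-[(2E)-3,7-dimethylocta-2,6-dien-1-yl]-4H-chromen-4-one | O=c1ccoc2cc(O[Si](C)(C)C(C)(C)C)c(C/C=C(\C)CCC=C(C)C)c(O[Si](C)(C)C(C)(C)C)c12
F10 | step 4 | (2S)-5,7-bis(tert-butyldimethylsilyloxy)-6-[(2E)-3,7-dimethylocta-2,6-dien-1-yl]-2-(3-hydroxy-4-methoxyphenyl)-2,3-dihydro-4H-chromen-4-one | COc1ccc([C@@H]2CC(=O)c3c(cc(O[Si](C)(C)C(C)(C)C)c(C/C=C(\C)CCC=C(C)C)c3O[Si](C)(C)C(C)(C)C)O2)cc1O
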